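**Plan**

- The retrosynthesis first cuts the two ring A–CH2 bonds to the 4-hydroxybenzyl groups (twofold p-quinone methide benzylation). It then cuts the ring B–C bond of the two-carbon bridge (Sonogashira, with the alkyne as the latent CH2CH2), and last the ring B–CH2 bond of the third benzyl group (Negishi).
- The key step rests on ring A: its methoxy and hydroxy oxygens are meta to each other, so the two ring carbons flanking the CH2CH2 bridge are each ortho to one oxygen and para to the other.
- Forward, no ring is built. The ring B bromide comes from 3,5-dibromophenol (O-benzylation, mono-benzylation) and the ring A alkyne from 3-hydroxy-5-methoxybenzaldehyde (O-benzylation, homologation). The two are coupled, hydrogenated to the free triphenol bibenzyl, and this is benzylated twice on ring A with 4-hydroxybenzyl alcohol.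
- Stereochemistry: there is none to set.

Key step: step 7

Assumption: the target has no stereocentre and no stereogenic double bond, so it is achiral and the route needs no stereocontrol.

**Route**

Step 1
Reactants: 1 3,5-dibromophenol
Product: 2 1-(benzyloxy)-3,5-dibromobenzene
Conditions: BnBr (1.1 equiv), K2CO3, DMF, rt
Reagents that add atoms: benzyl bromide, BrCc1ccccc1
Why: Williamson ether synthesis; the phenoxide displaces bromide from benzyl bromide and the aryl bromides are inert.

Step 2
Reactants: 2 1-(benzyloxy)-3,5-dibromobenzene (2.5 equiv, excess recovered); 3 4-(benzyloxy)benzyl chloride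
Product: 5 1-(benzyloxy)-3-bromo-5-[4-(benzyloxy)benzyl]benzene, via [4-(benzyloxy)benzyl]zinc chloride 4 (not isolated)
Conditions: 3, Zn dust, LiCl, THF, 25 °C; then 2, Pd(PPh3)4 (3 mol%), THF, 50 °C
Reagents that add atoms: none
Why: LiCl-promoted zinc insertion into the benzylic C–Cl bond gives 4, which undergoes Negishi coupling at one C–Br of 2; the excess of the symmetric dibromide, and the slower oxidative addition of the product once the second bromine is replaced by an alkyl group, should hold the reaction at mono-coupling.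

Step 3
Reactants: 6 3-hydroxy-5-methoxybenzaldehyde
Product: 7 3-(benzyloxy)-5-methoxybenzaldehyde
Conditions: BnBr (1.1 equiv), K2CO3, DMF, rt
Reagents that add atoms: benzyl bromide, BrCc1ccccc1
Why: Williamson ether synthesis at the only acidic OH; the non-enolisable aldehyde is untouched by carbonate.

Step 4
Reactants: 7 3-(benzyloxy)-5-methoxybenzaldehyde
Product: 8 1-(benzyloxy)-3-ethynyl-5-methoxybenzene
Conditions: dimethyl (1-diazo-2-oxopropyl)phosphonate (1.3 equiv), K2CO3 (2 equiv), MeOH–THF, 0 °C to rt
Reagents that add atoms: dimethyl (1-diazo-2-oxopropyl)phosphonate (Ohira–Bestmann reagent), COP(=O)(OC)C(=[N+]=[N-])C(C)=O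
Why: Seyferth–Gilbert homologation in its Ohira–Bestmann form; methanolysis frees the diazomethylphosphonate anion, which adds to the aldehyde, eliminates dimethyl phosphate, and the diazoalkene loses N2 with a 1,2-hydrogen shift to give the terminal alkyne, the ethers being stable to K2CO3/MeOH.

Step 5
Reactants: 5 1-(benzyloxy)-3-bromo-5-[4-(benzyloxy)benzyl]benzene; 8 1-(benzyloxy)-3-ethynyl-5-methoxybenzene
Product: 9 1-(benzyloxy)-3-[4-(benzyloxy)benzyl]-5-{[3-(benzyloxy)-5-methoxyphenyl]ethynyl}benzene
Conditions: PdCl2(PPh3)2 (3 mol%), CuI (3 mol%), Et3N–DMF, 80 °C, degassed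
Reagents that add atoms: none
Why: Sonogashira coupling of the single aryl bromide with the single terminal alkyne; heating compensates for the slow oxidative addition of an unactivated aryl bromide, and the ethers are inert.

Step 6
Reactants: 9 1-(benzyloxy)-3-[4-(benzyloxy)benzyl]-5-{[3-(benzyloxy)-5-methoxyphenyl]ethynyl}benzene
Product: 10 3-[2-(3-hydroxy-5-methoxyphenyl)ethyl]-5-[(4-hydroxyphenyl)methyl]phenol
Conditions: H2 (1 atm), 10% Pd/C, THF–MeOH, rt
Reagents that add atoms: none
Why: Heterogeneous hydrogenation saturates the diarylalkyne to the CH2CH2 bridge and cleaves the three aryl benzyl ethers by hydrogenolysis on the same catalyst; the diarylmethane C–C bonds, the methyl ether and the arenes are stable at 1 atm.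

Step 7
Reactants: 10 3-[2-(3-hydroxy-5-methoxyphenyl)ethyl]-5-[(4-hydroxyphenyl)methyl]phenol; 11 4-hydroxybenzyl alcohol (2.2 equiv)
Product: 15 3-{2-[3-hydroxy-2,6-bis(4-hydroxybenzyl)-5-methoxyphenyl]ethyl}-5-(4-hydroxybenzyl)phenol (target), via p-quinone methide (4-methylidenecyclohexa-2,5-dien-1-one) 12 (not isolated), via 3-{2-[5-hydroxy-2-(4-hydroxybenzyl)-3-methoxyphenyl]ethyl}-5-(4-hydroxybenzyl)phenol 13 (not isolated), via 3-{2-[3-hydroxy-2-(4-hydroxybenzyl)-5-methoxyphenyl]ethyl}-5-(4-hydroxybenzyl)phenol 14 (not isolated)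
Conditions: 11 added over several hours, TsOH·H2O (10 mol%), 1,4-dioxane–H2O (1:1, degassed), 70 °C, Ar
Reagents that add atoms: none
Why: Acid-assisted loss of water from 11 gives the p-quinone methide 12 (reacting as its O-protonated form, the 4-hydroxybenzyl cation), whose exocyclic carbon is attacked by ring A of 10 at a carbon flanking the CH2CH2 bridge; rearomatisation of both partners gives the mono-benzylated bibenzyls 13 and 14, and a second alkylation at the other flanking carbon converges both on 15. The closest known reaction type is the acid- or heat-promoted Friedel–Crafts benzylation of resorcinol-type arenes by p-quinone methides generated from 4-hydroxybenzyl alcohols. Two C–C bonds form, no ring closes and no stereocentre arises. The step needs selectivity for ring A over ring B and the 4-hydroxyphenyl rings, and within ring A for the two flanking carbons over the carbon between the oxygens: only ring A has two meta-disposed oxygen donors acting in concert, and each flanking carbon is para to one of them, whereas the third carbon is only ortho to both. Slow addition of 11 keeps the electrophile scarce, so that it should be taken by the most nucleophilic ring and not by 11 itself, about two equivalents limit over-alkylation, and mono-benzylated material can be resubmitted.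

**Compound list**

1 | 3,5-dibromophenol | Oc1cc(Br)cc(Br)c1 | starting material
2 | 1-(benzyloxy)-3,5-dibromobenzene | Brc1cc(Br)cc(OCc2ccccc2)c1 | intermediate
3 | 4-(benzyloxy)benzyl chloride | ClCc1ccc(OCc2ccccc2)cc1 | starting material
4 | [4-(benzyloxy)benzyl]zinc chloride | Cl[Zn]Cc1ccc(OCc2ccccc2)cc1 | intermediate
5 | 1-(benzyloxy)-3-bromo-5-[4-(benzyloxy)benzyl]benzene | Brc1cc(Cc2ccc(OCc3ccccc3)cc2)cc(OCc2ccccc2)c1 | intermediate
6 | 3-hydroxy-5-methoxybenzaldehyde | COc1cc(O)cc(C=O)c1 | starting material
7 | 3-(benzyloxy)-5-methoxybenzaldehyde | COc1cc(OCc2ccccc2)cc(C=O)c1 | intermediate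
8 | 1-(benzyloxy)-3-ethynyl-5-methoxybenzene | COc1cc(OCc2ccccc2)cc(C#C)c1 | intermediate
9 | 1-(benzyloxy)-3-[4-(benzyloxy)benzyl]-5-{[3-(benzyloxy)-5-methoxyphenyl]ethynyl}benzene | COc1cc(OCc2ccccc2)cc(C#Cc2cc(OCc3ccccc3)cc(Cc3ccc(OCc4ccccc4)cc3)c2)c1 | intermediate
10 | 3-[2-(3-hydroxy-5-methoxyphenyl)ethyl]-5-[(4-hydroxyphenyl)methyl]phenol | COc1cc(O)cc(CCc2cc(O)cc(Cc3ccc(O)cc3)c2)c1 | intermediate
11 | 4-hydroxybenzyl alcohol | OCc1ccc(O)cc1 | starting material
12 | p-quinone methide (4-methylidenecyclohexa-2,5-dien-1-one) | C=C1C=CC(=O)C=C1 | intermediate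
13 | 3-{2-[5-hydroxy-2-(4-hydroxybenzyl)-3-methoxyphenyl]ethyl}-5-(4-hydroxybenzyl)phenol | COc1cc(O)cc(CCc2cc(O)cc(Cc3ccc(O)cc3)c2)c1Cc1ccc(O)cc1 | intermediate
14 | 3-{2-[3-hydroxy-2-(4-hydroxybenzyl)-5-methoxyphenyl]ethyl}-5-(4-hydroxybenzyl)phenol | COc1cc(O)c(Cc2ccc(O)cc2)c(CCc2cc(O)cc(Cc3ccc(O)cc3)c2)c1 | intermediate
15 | 3-{2-[3-hydroxy-2,6-bis(4-hydroxybenzyl)-5-methoxyphenyl]ethyl}-5-(4-hydroxybenzyl)phenol | COc1cc(O)c(Cc2ccc(O)cc2)c(CCc2cc(O)cc(Cc3ccc(O)cc3)c2)c1Cc1ccc(O)cc1 | target

**Step count and risks**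

Total steps: 7. Longest linear sequence: 5 steps (1, 2, 5, 6, 7; the branch 3, 4, 5, 6, 7 is equally long).

Steps most likely to fail:

1. Step 7. The alkylation may be indiscriminate: attack at the ring A carbon between the two oxygens, attack on the mono-oxygenated rings, over-alkylation and self-condensation of the quinone methide would give a mixture of congeners from which the target is hard to separate. The fallback sets out from 10 and comes back at 15, and fixes the two sites by halogenation and cross-coupling instead of electrophilic benzylation. The three phenols of 10 would be re-benzylated (BnBr, K2CO3, DMF) to 1-(benzyloxy)-3-[4-(benzyloxy)benzyl]-5-{2-[3-(benzyloxy)-5-methoxyphenyl]ethyl}benzene F1. NBS (2 equiv, MeCN, 0 °C) should brominate the dialkoxy ring at its two carbons para to oxygen, as is usual for 5-alkylresorcinol diethers, giving 1-(benzyloxy)-3-(2-{3-(benzyloxy)-5-[4-(benzyloxy)benzyl]phenyl}ethyl)-2,4-dibromo-5-methoxybenzene F2. Twofold Negishi coupling with 4 (made again from 3, Zn and LiCl; Pd(OAc)2, SPhos, THF, 60 °C) would give the pentabenzyl ether 1-(benzyloxy)-2,4-bis[4-(benzyloxy)benzyl]-3-(2-{3-(benzyloxy)-5-[4-(benzyloxy)benzyl]phenyl}ethyl)-5-methoxybenzene F3. Hydrogenolysis of its five benzyl ethers (H2, Pd/C, THF–MeOH) would give 15.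

2. Step 2. A second cross-coupling at the remaining bromide and Wurtz-type homocoupling of the electron-rich benzylic zinc reagent may erode the mono-benzylated product. The fallback sets out from 2 and comes back at 5, and reverses the polarity so that mono-functionalisation is fixed by stoichiometric halogen–metal exchange. Bromine–lithium exchange (n-BuLi, 1.0 equiv, Et2O, −78 °C) would give [3-(benzyloxy)-5-bromophenyl]lithium F4. This adds to commercial 4-(benzyloxy)benzaldehyde (O=Cc1ccc(OCc2ccccc2)cc1) to give racemic [3-(benzyloxy)-5-bromophenyl][4-(benzyloxy)phenyl]methanol F5 after NH4Cl quench. Ionic deoxygenation of this doubly benzylic alcohol (Et3SiH, TFA, CH2Cl2, 0 °C) would give 5.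

3. Step 5. Oxidative addition of the unactivated, alkoxy-substituted aryl bromide may be slow enough that copper-mediated oxidative dimerisation of the alkyne consumes 8. The fallback sets out from 7 (with 5 as partner) and comes back at 10, replacing the alkyne by a styrene and the copper acetylide pathway by carbopalladation. Wittig methylenation of 7 (Ph3PCH3Br, KOtBu, THF, 0 °C) would give 1-(benzyloxy)-3-ethenyl-5-methoxybenzene F6. Mizoroki–Heck coupling with 5 (Pd(OAc)2, P(o-tol)3, Et3N, DMF, 100 °C) would give 1-(benzyloxy)-3-[4-(benzyloxy)benzyl]-5-{(E)-2-[3-(benzyloxy)-5-methoxyphenyl]ethenyl}benzene F7. Hydrogenation (H2, Pd/C, THF–MeOH) would saturate the alkene and cleave the three benzyl ethers to give 10.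

**Further compounds**

F1 | step 7 | 1-(benzyloxy)-3-[4-(benzyloxy)benzyl]-5-{2-[3-(benzyloxy)-5-methoxyphenyl]ethyl}benzene | COc1cc(OCc2ccccc2)cc(CCc2cc(OCc3ccccc3)cc(Cc3ccc(OCc4ccccc4)cc3)c2)c1
F2 | step 7 | 1-(benzyloxy)-3-(2-{3-(benzyloxy)-5-[4-(benzyloxy)benzyl]phenyl}ethyl)-2,4-dibromo-5-methoxybenzene | COc1cc(OCc2ccccc2)c(Br)c(CCc2cc(OCc3ccccc3)cc(Cc3ccc(OCc4ccccc4)cc3)c2)c1Br
F3 | step 7 | 1-(benzyloxy)-2,4-bis[4-(benzyloxy)benzyl]-3-(2-{3-(benzyloxy)-5-[4-(benzyloxy)benzyl]phenyl}ethyl)-5-methoxybenzene | COc1cc(OCc2ccccc2)c(Cc2ccc(OCc3ccccc3)cc2)c(CCc2cc(OCc3ccccc3)cc(Cc3ccc(OCc4ccccc4)cc3)c2)c1Cc1ccc(OCc2ccccc2)cc1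
F4 | step 2 | [3-(benzyloxy)-5-bromophenyl]lithium | [Li]c1cc(Br)cc(OCc2ccccc2)c1
F5 | step 2 | rac-[3-(benzyloxy)-5-bromophenyl][4-(benzyloxy)phenyl]methanol | OC(c1ccc(OCc2ccccc2)cc1)c1cc(Br)cc(OCc2ccccc2)c1
F6 | step 5 | 1-(benzyloxy)-3-ethenyl-5-methoxybenzene | COc1cc(OCc2ccccc2)cc(C=C)c1
F7 | step 5 | 1-(benzyloxy)-3-[4-(benzyloxy)benzyl]-5-{(E)-2-[3-(benzyloxy)-5-methoxyphenyl]ethenyl}benzene | COc1cc(OCc2ccccc2)cc(/C=C/c2cc(OCc3ccccc3)cc(Cc3ccc(OCc4ccccc4)cc3)c2)c1
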